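**Retrosynthetic overview**

- The sulfate ester and the two free phenols are revealed last: the O–S bond is cut back to a 5,7-di-O-benzyl flavonol, and its C3–OH is traced to oxidation of the C2=C3 bond of the corresponding flavone.
- The flavone is cut through three bonds of ring C (C4–C4a, C8a–O1, O1–C2). This gives a 3,5-bis(benzyloxy)benzyne, stored as an o-silylaryl triflate, and 3-(4-methoxyphenyl)propiolic acid, which already carries C2, C3, the C4 carbonyl and ring B.
- The feature used is in ring A: the neighbouring carbons C4a and C8a bear the carbonyl carbon C4 and the ring oxygen O1, with the C5 oxygen ortho and the C7 oxygen para to C4a. A 3,5-dialkoxyaryne gives this pattern when oxygen adds at its unflanked terminus and the acyl group ends on the alkoxy-flanked terminus.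
- Rings A and B are purchased benzenes; ring C is the only ring made, closed in the fragment-joining step by 6-endo oxa-Michael addition.

Key step: step 5

Remark: the target is taken as the neutral hydrogen sulfate as drawn. Because aryl hydrogen sulfates are acid-labile, the sulfate is carried as its triethylammonium salt and the free acid is liberated only in the last, cold operation.

**Route**

Step 1
Reactants: 1 3,5-bis(benzyloxy)phenol
Product: 2 3,5-bis(benzyloxy)phenyl N-isopropylcarbamate
Conditions: i-PrNCO, Et3N (cat.), CH2Cl2, rt
Reagents that add atoms: isopropyl isocyanate, CC(C)N=C=O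
Why: Amine-catalysed addition of the single phenolic O–H across the isocyanate (carbamoylation) should proceed cleanly and installs a removable secondary carbamate as the directing group for ortho-metalation.

Step 2
Reactants: 2 3,5-bis(benzyloxy)phenyl N-isopropylcarbamate
Product: 6 3,5-bis(benzyloxy)-2-(trimethylsilyl)phenyl N-isopropylcarbamate, via N-silyl carbamate 3 (not isolated), via ortho-lithiated N-silyl carbamate 4 (not isolated), via C,N-bis(trimethylsilyl) carbamate 5 (not isolated)
Conditions: TMSOTf, TMEDA, Et2O, 0 °C to rt; n-BuLi, TMEDA, −78 °C; TMSCl, −78 °C to rt; sat. aq. NH4Cl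
Reagents that add atoms: chlorotrimethylsilane, C[Si](C)(C)Cl
Why: In situ N-silylation makes the carbamate behave as a tertiary directing group, so directed ortho-metalation by n-BuLi/TMEDA should occur at the C–H flanked by the carbamate and a benzyloxy group (the two such sites are equivalent), and TMSCl quench gives the aryl silane, the labile N–Si bond being hydrolysed on work-up.

Step 3
Reactants: 6 3,5-bis(benzyloxy)-2-(trimethylsilyl)phenyl N-isopropylcarbamate
Product: 8 3,5-bis(benzyloxy)-2-(trimethylsilyl)phenyl trifluoromethanesulfonate, via 2-silylphenoxide 7 (not isolated)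
Conditions: Et2NH, DBU, MeCN, 40 °C; then PhNTf2, rt
Reagents that add atoms: N-phenylbis(trifluoromethanesulfonimide), O=S(=O)(N(c1ccccc1)S(=O)(=O)C(F)(F)F)C(F)(F)F
Why: DBU-induced E1cB fragmentation of the N–H carbamate releases the phenoxide (the isocyanate is scavenged by Et2NH as a urea), and O-triflation by PhNTf2 in the same pot keeps the electron-rich, protodesilylation-prone silylphenol away from acid.

Step 4
Reactants: 9 4-ethynylanisole
Product: 12 3-(4-methoxyphenyl)propiolic acid, via lithium acetylide 10 (not isolated), via lithium propiolate salt 11 (not isolated)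
Conditions: n-BuLi, THF, −78 °C; CO2, −78 °C to rt; 1 M HCl
Reagents that add atoms: carbon dioxide, O=C=O
Why: Deprotonation of the terminal alkyne and carboxylation of the lithium acetylide with CO2 is the standard entry to arylpropiolic acids.

Step 5
Reactants: 8 3,5-bis(benzyloxy)-2-(trimethylsilyl)phenyl trifluoromethanesulfonate (1.5 equiv); 12 3-(4-methoxyphenyl)propiolic acid
Product: 15 5,7-bis(benzyloxy)-4'-methoxyflavone, via 3,5-bis(benzyloxy)benzyne 13 (not isolated), via 2-hydroxyaryl ynone 14 (not isolated)
Conditions: CsF (4 equiv), THF, sealed tube, 125 °C; then K2CO3, acetone, 50 °C on the crude if 14 persists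
Reagents that add atoms: none
Why: Fluoride attacks silicon and triflate leaves to unveil the aryne; the caesium propiolate adds through oxygen to the aryne terminus remote from the flanking benzyloxy group, and the aryl anion generated next to that C–O bond attacks the ester carbonyl, the four-membered adduct opening to the 2-acylphenoxide (formal insertion of the aryne into the acid C–O bond, making C8a–O1 and C4–C4a). The closest known reaction type is the fluoride-induced intermolecular C–O addition of carboxylic acids to arynes from o-silylaryl triflates, which gives o-hydroxyaryl ketones and, with arylpropiolic acids, flavones. Ring C is closed by 6-endo-dig oxa-Michael addition of the phenoxide to the ynone β-carbon (O1–C2), with protonation at C3. No stereocentre is formed. The step needs, first, aryne regioselectivity, secured by the inductive and distortion effect of the 3-benzyloxy group, which makes the distal terminus electrophilic and stabilises the ortho anion; second, acyl transfer in preference to protonation of the aryl anion, favoured by the high temperature and aprotic medium; and third, 6-endo over 5-exo closure, favoured by the polarisation of the anisyl ynone toward β-attack under basic aprotic conditions.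

Step 6
Reactants: 15 5,7-bis(benzyloxy)-4'-methoxyflavone
Product: 16 rac-5,7-bis(benzyloxy)-4'-methoxyflavone 2,3-epoxide (cis-fused oxirane on C2–C3)
Conditions: dimethyldioxirane (ca. 0.08 M in acetone), CH2Cl2, 0 °C to rt, dark
Reagents that add atoms: dimethyldioxirane, CC1(C)OO1
Why: Electrophilic epoxidation of the oxygen-substituted C2=C3 bond by dimethyldioxirane runs under neutral conditions with acetone as the only by-product; the two new stereocentres are necessarily cis on the fused oxirane and form as a racemate, which is of no consequence because both are erased in step 7.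

Step 7
Reactants: 16 rac-5,7-bis(benzyloxy)-4'-methoxyflavone 2,3-epoxide
Product: 17 5,7-bis(benzyloxy)-3-hydroxy-4'-methoxyflavone
Conditions: p-TsOH·H2O (cat.), CH2Cl2, rt
Reagents that add atoms: none
Why: Acid-catalysed opening of the oxirane at C2 (cation stabilised by O1 and the anisyl group) followed by loss of the C3 proton re-aromatises the pyranone, an epoxide-to-flavonol isomerisation.

Step 8
Reactants: 17 5,7-bis(benzyloxy)-3-hydroxy-4'-methoxyflavone
Product: 18 triethylammonium 5,7-bis(benzyloxy)-4'-methoxyflavon-3-yl sulfate
Conditions: SO3·pyridine (5 equiv), pyridine, 40 °C; then Et3N, MeOH, 0 °C; SiO2 (CH2Cl2–MeOH–Et3N)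
Reagents that add atoms: sulfur trioxide–pyridine complex, [O-]S(=O)(=O)[n+]1ccccc1; triethylamine, CCN(CC)CC
Why: O-sulfation of the only free hydroxyl with the SO3·pyridine complex, followed by exchange of the counter-ion to triethylammonium, should give an organic-soluble, chromatographable sulfate monoester salt.

Step 9
Reactants: 18 triethylammonium 5,7-bis(benzyloxy)-4'-methoxyflavon-3-yl sulfate
Product: 19 triethylammonium kaempferide 3-O-sulfate (triethylammonium 5,7-dihydroxy-4'-methoxyflavon-3-yl sulfate)
Conditions: H2 (1 atm), 10% Pd/C, THF–MeOH, rt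
Reagents that add atoms: none
Why: Catalytic hydrogenolysis of the two aryl benzyl ethers over Pd/C is neutral, so the sulfate salt, the aryl methyl ether and the pyranone should survive.

Step 10
Reactants: 19 triethylammonium kaempferide 3-O-sulfate
Product: 20 kaempferide 3-O-sulfate (5,7-dihydroxy-4'-methoxyflavon-3-yl hydrogen sulfate)
Conditions: Dowex 50W-X8 (H+ form), H2O–MeOH, 0–4 °C; immediate lyophilisation
Reagents that add atoms: none
Why: Cation exchange on a sulfonic-acid resin replaces triethylammonium by a proton to give the hydrogen sulfate form, and cold handling with immediate freeze-drying should limit autocatalytic hydrolysis of the sulfate ester.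

**Compound list**

1 | 3,5-bis(benzyloxy)phenol | Oc1cc(OCc2ccccc2)cc(OCc2ccccc2)c1 | starting material
2 | 3,5-bis(benzyloxy)phenyl N-isopropylcarbamate | CC(C)NC(=O)Oc1cc(OCc2ccccc2)cc(OCc2ccccc2)c1 | intermediate
3 | 3,5-bis(benzyloxy)phenyl N-isopropyl-N-(trimethylsilyl)carbamate | CC(C)N(C(=O)Oc1cc(OCc2ccccc2)cc(OCc2ccccc2)c1)[Si](C)(C)C | intermediate
4 | 3,5-bis(benzyloxy)-2-lithiophenyl N-isopropyl-N-(trimethylsilyl)carbamate | CC(C)N(C(=O)Oc1cc(OCc2ccccc2)cc(OCc2ccccc2)c1[Li])[Si](C)(C)C | intermediate
5 | 3,5-bis(benzyloxy)-2-(trimethylsilyl)phenyl N-isopropyl-N-(trimethylsilyl)carbamate | CC(C)N(C(=O)Oc1cc(OCc2ccccc2)cc(OCc2ccccc2)c1[Si](C)(C)C)[Si](C)(C)C | intermediate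
6 | 3,5-bis(benzyloxy)-2-(trimethylsilyl)phenyl N-isopropylcarbamate | CC(C)NC(=O)Oc1cc(OCc2ccccc2)cc(OCc2ccccc2)c1[Si](C)(C)C | intermediate
7 | 3,5-bis(benzyloxy)-2-(trimethylsilyl)phenol (present as its phenoxide, drawn neutral) | C[Si](C)(C)c1c(O)cc(OCc2ccccc2)cc1OCc1ccccc1 | intermediate
8 | 3,5-bis(benzyloxy)-2-(trimethylsilyl)phenyl trifluoromethanesulfonate | C[Si](C)(C)c1c(OCc2ccccc2)cc(OCc2ccccc2)cc1OS(=O)(=O)C(F)(F)F | intermediate
9 | 4-ethynylanisole | COc1ccc(C#C)cc1 | starting material
10 | lithium (4-methoxyphenyl)acetylide | COc1ccc(C#C[Li])cc1 | intermediate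
11 | lithium 3-(4-methoxyphenyl)propiolate | COc1ccc(C#CC(=O)[O-])cc1.[Li+] | intermediate
12 | 3-(4-methoxyphenyl)propiolic acid | COc1ccc(C#CC(=O)O)cc1 | intermediate
13 | 3,5-bis(benzyloxy)benzyne | C1#CC(OCc2ccccc2)=CC(OCc2ccccc2)=C1 | intermediate
14 | 1-[2,4-bis(benzyloxy)-6-hydroxyphenyl]-3-(4-methoxyphenyl)prop-2-yn-1-one (present as its phenoxide, drawn neutral) | COc1ccc(C#CC(=O)c2c(O)cc(OCc3ccccc3)cc2OCc2ccccc2)cc1 | intermediate
15 | 5,7-bis(benzyloxy)-4'-methoxyflavone | COc1ccc(-c2cc(=O)c3c(OCc4ccccc4)cc(OCc4ccccc4)cc3o2)cc1 | intermediate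
16 | rac-5,7-bis(benzyloxy)-4'-methoxyflavone 2,3-epoxide (racemate, one enantiomer drawn, cis ring fusion) | COc1ccc(cc1)[C@@]12O[C@@H]1C(=O)c1c(OCc3ccccc3)cc(OCc3ccccc3)cc1O2 | intermediate
17 | 5,7-bis(benzyloxy)-3-hydroxy-4'-methoxyflavone | COc1ccc(-c2oc3cc(OCc4ccccc4)cc(OCc4ccccc4)c3c(=O)c2O)cc1 | intermediate
18 | triethylammonium 5,7-bis(benzyloxy)-4'-methoxyflavon-3-yl sulfate | COc1ccc(-c2oc3cc(OCc4ccccc4)cc(OCc4ccccc4)c3c(=O)c2OS(=O)(=O)[O-])cc1.CC[NH+](CC)CC | intermediate
19 | triethylammonium kaempferide 3-O-sulfate | COc1ccc(-c2oc3cc(O)cc(O)c3c(=O)c2OS(=O)(=O)[O-])cc1.CC[NH+](CC)CC | intermediate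
20 | kaempferide 3-O-sulfate | COc1ccc(-c2oc3cc(O)cc(O)c3c(=O)c2OS(=O)(=O)O)cc1 | target

**Step count**

Total step count: 10. Longest linear sequence: 9 steps (steps 1, 2, 3, 5, 6, 7, 8, 9, 10, from 1 to 20); step 4 is the one-step branch.

**Steps most likely to fail**

Step 5. The aryl anion may be protonated before the acyl group migrates, which stops the sequence at simple O-arylation. The propiolate may also decarboxylate at the reaction temperature, the aryne may be captured at the wrong terminus, or the phenoxide may close 5-exo. The fallback sets out from 2 and 12 and comes back at 15. Acid 12 is coupled with N,O-dimethylhydroxylamine hydrochloride (EDC·HCl, N-methylmorpholine, CH2Cl2) to the Weinreb amide N-methoxy-N-methyl-3-(4-methoxyphenyl)propiolamide F1. Carbamate 2 is N-silylated and ortho-lithiated as in step 2 (through 3 and 4), and the aryllithium 4 is acylated with F1 at −78 °C (Weinreb ketone synthesis). Aqueous work-up should give 3,5-bis(benzyloxy)-2-[3-(4-methoxyphenyl)propioloyl]phenyl N-isopropylcarbamate F2. Treatment of F2 with Et2NH and DBU in MeCN cleaves the carbamate to the phenoxide of 14, which should close to flavone 15, either directly or by addition–elimination on the β-diethylamino enone.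

Step 2. The base may deprotonate a benzylic CH2 of the ethers (followed by Wittig rearrangement), the carbamate may migrate by anionic ortho-Fries rearrangement on warming, or metalation may occur between the two benzyloxy groups. The fallback sets out from 1 and comes back at 8, bypassing steps 1 to 3. Phenol 1 is brominated ortho to the hydroxyl (NBS, cat. i-Pr2NH, CH2Cl2, 0 °C) to 2-bromo-3,5-bis(benzyloxy)phenol F3. F3 is silylated with hexamethyldisilazane (THF, reflux) to [2-bromo-3,5-bis(benzyloxy)phenoxy]trimethylsilane F4. Treatment of F4 with n-BuLi in THF at −78 °C effects bromine–lithium exchange, which is faster than C–H deprotonation, and the 1,3 O-to-C silyl shift (retro-Brook rearrangement) gives the lithium phenoxide of 7. Trapping with Tf2O should give 8.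

Step 6. Oxidation may occur at the electron-rich ring A or at the benzylic C–H bonds faster than at the C2=C3 bond, or the oxirane may be opened prematurely by adventitious water with ring contraction. The fallback sets out from 15 and comes back at 17, bypassing 16. Flavone 15 is lithiated at C3 with lithium diisopropylamide (THF, −78 °C) and trapped with B(OMe)3 to give dimethyl [5,7-bis(benzyloxy)-4'-methoxyflavon-3-yl]boronate F5. F5 is oxidised in the same flask with H2O2/AcOH (boronate oxidation) to flavonol 17.

**Further compounds**

F1 | step 5 | N-methoxy-N-methyl-3-(4-methoxyphenyl)propiolamide | COc1ccc(C#CC(=O)N(C)OC)cc1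
F2 | step 5 | 3,5-bis(benzyloxy)-2-[3-(4-methoxyphenyl)propioloyl]phenyl N-isopropylcarbamate | COc1ccc(C#CC(=O)c2c(OC(=O)NC(C)C)cc(OCc3ccccc3)cc2OCc2ccccc2)cc1
F3 | step 2 | 2-bromo-3,5-bis(benzyloxy)phenol | Oc1cc(OCc2ccccc2)cc(OCc2ccccc2)c1Br
F4 | step 2 | [2-bromo-3,5-bis(benzyloxy)phenoxy]trimethylsilane | C[Si](C)(C)Oc1cc(OCc2ccccc2)cc(OCc2ccccc2)c1Br
F5 | step 6 | dimethyl [5,7-bis(benzyloxy)-4'-methoxyflavon-3-yl]boronate | COc1ccc(-c2oc3cc(OCc4ccccc4)cc(OCc4ccccc4)c3c(=O)c2B(OC)OC)cc1
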